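The unit I counted in was the turnover of partner B: one molecule of it taken, either by substrate to give open intermediate or by partner A to give second intermediate. The same charges went into each of these set-ups:

| flask | substrate | partner A | partner B | time | remark |
|---|---|---|---|---|---|
| Saturday's | 0.059 M | 1.10 equiv | 1.05 equiv (fed, over 2.00 min) | 2.5 min | all but partner B at the start; partner B goes in evenly over 2.00 min, the run ends at 2.5 min |
| Wednesday's | 0.059 M | 1.10 equiv | 1.05 equiv |  | one stirred flow tank at steady state, fed with the mixture as stated, mean residence time 2.5 min |
| Thursday's | 0.059 M (fed, over 2.00 min) | 1.10 equiv | 1.05 equiv | 2.5 min | all but substrate at the start; substrate goes in evenly over 2.00 min, the run ends at 2.5 min |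
| Friday's | 0.059 M | 1.10 equiv | 1.05 equiv | 2.5 min | a closed flask charged with all of it at once and left for 2.5 min |

- the set-up with the highest amount of open intermediate at the outlet or at the end, in percent of the substrate put in ("none" if the first two lie within 2 percentage points) (Saturday's / Wednesday's / Thursday's / Friday's / none)
- amount of open intermediate at the outlet or at the end, in percent of the substrate put in, Saturday's
- amount of open intermediate at the outlet or at the end, in percent of the substrate put in, Wednesday's
- amount of open intermediate at the outlet or at the end, in percent of the substrate put in, Thursday's
- amount of open intermediate at the outlet or at the end, in percent of the substrate put in, Friday's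

- where a step has two of a species, its rate is k times that concentration squared, and two are used at each turn
- the stated concentrations are those of everything mixed, before any reaction; amounts are the same in each set-up
- the feed brings no volume worth counting
- run time (Saturday's): 2.5 min

What looked contradictory was this. The constant of the step from substrate to open intermediate, 2.9 M⁻¹ s⁻¹, stands 6.17 times above that of the step from partner A to second intermediate, 0.47 M⁻¹ s⁻¹. With partner B as charged, the half-life of substrate by its step alone is 0.064 min, so 39.1 such half-lives fit into the run. And yet I reckoned that partner A takes the lead early in Thursday's flask.

It cleared up once I set each constant beside its concentrations. At the start of Friday's flask, with substrate and partner A as charged, substrate gets 5.61 turnovers for each one on partner A. In Thursday's flask substrate is held low early on and takes partner B about as fast as the feed brings it, 0.0295 M min⁻¹, while partner A takes it at 0.113 M min⁻¹, which is faster. The ratio is 0.260. This is the split, a selectivity factor: the rate at which substrate takes partner B over the rate at which partner A takes it, early in a substrate feed. For a ranking of my own I scored each set-up by substrate's share of the turnovers: the share at the start for Friday's, the early share for Thursday's, and for Saturday's and Wednesday's the share at the start of Friday's divided by one plus 0.015 s⁻¹, the constant of the step to dormant form, times a mean wait, which I took as 1.00 min in Saturday's and 2.5 min in Wednesday's. That rough ranking put Friday's first.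

The forecast named Friday's, with 54 % for Saturday's, 51 % for Wednesday's, 33 % for Thursday's and 66 % for Friday's, holding of the substrate feed that "B then sits with A and mostly makes second intermediate".

    substrate + partner B → open intermediate (k1 = 2.9 M⁻¹ s⁻¹)
    partner B + partner A → second intermediate (k2 = 0.47 M⁻¹ s⁻¹)
    open intermediate + second intermediate → target (k3 = 0.25 M⁻¹ s⁻¹)
    2 second intermediate → homo product (k4 = 0.14 M⁻¹ s⁻¹)
    second intermediate → side product (k5 = 0.013 s⁻¹)
    substrate ⇌ dormant form (K6 = 1.4, k6 = 0.015 s⁻¹)

The flask gave Friday's as best, at 65.5 %, with Saturday's at 55.0 %, Wednesday's at 50.9 % and Thursday's at 31.3 %, so the forecast stood, and the order of addition was worth 34 percentage points between Friday's and Thursday's. Thursday's ended with 41.5 % of partner A left, Friday's with 74.0 %. The split of 0.260 gives partner A 79.4 % of the early turnovers in Thursday's; over the whole run it took 61.3 % of partner B's charge, a smaller share.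

In Thursday's flask with 0.15 M of substrate, equivalents held, the split drops to 0.102, below Thursday's own. That flask gave 16.0 % of open intermediate, against 31.3 %.

The constants used here come from no measurement.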